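The carbocycle is disconnected at the C4–C5 bond of the cyclohexenedione ring (7-oxabicyclo[4.1.0]heptene numbering: C1 farnesyl-bearing oxirane carbon, C4 the CH2OAc-bearing alkene carbon, C5 the carbonyl next to oxirane CH C6). The oxirane is made first, by Sharpless epoxidation of an open-chain Z-allylic alcohol, and carries both stereocentres. The key step is an intramolecular Nozaki–Hiyama–Kishi reaction of an acyclic (Z)-β-iodoenone epoxy-aldehyde, which closes the carbocycle in one operation. It exploits the cis-oxirane O7/C1/C6, which holds the C2 and C5 arms on one face, and the Z C3=C4 alkene, which points C4 at C5. One oxidation then gives the target.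

Key step: step 11

Remark: commercial (2E,6E)-farnesyl bromide is taken as the single geometric isomer; "farnesyl" means (2E,6E)-3,7,11-trimethyldodeca-2,6,10-trien-1-yl, TBS means tert-butyldimethylsilyl, and the locants C1–C6/O7 are those of the target core (C1 oxirane C with farnesyl, C2 C=O, C3 =CH, C4 =C–CH2OAc, C5 C=O, C6 oxirane CH, O7 oxirane O), used for the same atoms in all open-chain precursors.

Step 1
Reactants: 1 methyl 2-[bis(2,2,2-trifluoroethoxy)phosphoryl]acetate; 2 (2E,6E)-farnesyl bromide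
Product: 3 methyl 2-[bis(2,2,2-trifluoroethoxy)phosphoryl]-2-farnesylacetate (racemic)
Conditions: NaH, THF–DMF, 0 °C to rt
Reagents that add atoms: none
Why: C-alkylation (SN2) of the stabilised phosphonoacetate anion at the unhindered CH2 of the primary allylic bromide leaves the E,E-triene untouched, and the racemic α-centre disappears in step 2.

Step 2
Reactants: 3 methyl 2-[bis(2,2,2-trifluoroethoxy)phosphoryl]-2-farnesylacetate; 4 (tert-butyldimethylsilyloxy)acetaldehyde
Product: 5 methyl (2Z)-4-(TBS-oxy)-2-farnesylbut-2-enoate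
Conditions: KHMDS, 18-crown-6, THF, −78 °C
Reagents that add atoms: none
Why: In the Still–Gennari variant of the Horner–Wadsworth–Emmons olefination the electron-poor phosphonate with a dissociated potassium ion eliminates from the kinetic adduct, which places the ester (C2) cis to CH2OTBS (C5), the geometry that later puts both arms on one face of the oxirane.

Step 3
Reactants: 5 methyl (2Z)-4-(TBS-oxy)-2-farnesylbut-2-enoate
Product: 6 (2Z)-4-(TBS-oxy)-2-farnesylbut-2-en-1-ol
Conditions: DIBAL-H, CH2Cl2, −78 °C; Rochelle salt work-up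
Reagents that add atoms: none
Why: 1,2-Reduction of the enoate by DIBAL-H at low temperature gives the allylic alcohol without change of alkene geometry and without loss or migration of the silyl ether.

Step 4
Reactants: 6 (2Z)-4-(TBS-oxy)-2-farnesylbut-2-en-1-ol
Product: 7 [(2S,3R)-3-(TBS-oxymethyl)-2-farnesyloxiran-2-yl]methanol
Conditions: Ti(OiPr)4 (cat.), L-(+)-diethyl tartrate (cat.), t-BuOOH, 4 Å MS, CH2Cl2, −20 °C
Reagents that add atoms: tert-butyl hydroperoxide, CC(C)(C)OO
Why: In the Sharpless asymmetric epoxidation only the alkene of the titanium-bound allylic alcohol is oxidised, so the three isolated trisubstituted alkenes remain; syn addition to the Z-alkene fixes the cis relation of the C2 and C5 arms, and L-(+)-tartrate delivers oxygen to the face that sets C1 and C6 as in the target.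

Step 5
Reactants: 7 [(2S,3R)-3-(TBS-oxymethyl)-2-farnesyloxiran-2-yl]methanol
Product: 8 (2R,3R)-3-(TBS-oxymethyl)-2-farnesyloxirane-2-carbaldehyde
Conditions: TPAP (cat.), NMO, 4 Å MS, CH2Cl2, rt
Reagents that add atoms: none
Why: The neutral Ley–Griffith oxidation stops at the aldehyde, which sits on the quaternary C1 and therefore cannot enolise or epimerise (the change of descriptor is only a change of CIP priority).

Step 6
Reactants: 9 trimethyl(prop-2-yn-1-yloxy)silane
Product: 10 (Z)-trimethyl{[2,3-bis(trimethylstannyl)prop-2-en-1-yl]oxy}silane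
Conditions: Me3SnSnMe3, Pd(PPh3)4 (cat.), THF, 65 °C
Reagents that add atoms: hexamethylditin, C[Sn](C)(C)[Sn](C)(C)C
Why: Pd(0)-catalysed distannylation of a terminal alkyne (Sn–Sn oxidative addition, syn stannylpalladation, reductive elimination) places both tin groups cis, which fixes the later Z geometry of C3=C4.

Step 7
Reactants: 10 (Z)-trimethyl{[2,3-bis(trimethylstannyl)prop-2-en-1-yl]oxy}silane; 8 (2R,3R)-3-(TBS-oxymethyl)-2-farnesyloxirane-2-carbaldehyde
Product: 13 (2Z)-4-[(2S,3R)-3-(TBS-oxymethyl)-2-farnesyloxiran-2-yl]-2-(trimethylstannyl)but-2-ene-1,4-diol (both C2-carbinol epimers), via vinyllithium 11 (not isolated), via TMS ether adduct 12 (not isolated)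
Conditions: MeLi, THF, −78 °C; then 8, −78 °C; H2O quench; then citric acid (cat.), MeOH, 0 °C
Reagents that add atoms: none
Why: Tin–lithium exchange takes the less hindered terminal stannyl group and gives the less substituted, configurationally stable vinyllithium, which adds 1,2 to the non-enolisable aldehyde (the C2 carbinol centre forms as a mixture and is erased in step 10), and mild acidic methanolysis removes only the TMS ether.

Step 8
Reactants: 13 (2Z)-4-[(2S,3R)-3-(TBS-oxymethyl)-2-farnesyloxiran-2-yl]-2-(trimethylstannyl)but-2-ene-1,4-diol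
Product: 15 (2Z)-4-hydroxy-2-iodo-4-[(2S,3R)-3-(TBS-oxymethyl)-2-farnesyloxiran-2-yl]but-2-en-1-yl acetate, via stannyl acetate 14 (not isolated)
Conditions: Ac2O (1 equiv), pyridine, CH2Cl2, −10 °C; then I2 (1 equiv), 0 °C
Reagents that add atoms: acetic anhydride, CC(=O)OC(C)=O; iodine, II
Why: Acetylation selects the primary allylic hydroxyl over the secondary, neopentyl-like C2 carbinol, and the following iododestannylation (ipso substitution with retention) is far faster than any reaction of iodine with the trisubstituted alkenes.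

Step 9
Reactants: 15 (2Z)-4-hydroxy-2-iodo-4-[(2S,3R)-3-(TBS-oxymethyl)-2-farnesyloxiran-2-yl]but-2-en-1-yl acetate
Product: 16 (2Z)-4-hydroxy-4-[(2S,3R)-3-(hydroxymethyl)-2-farnesyloxiran-2-yl]-2-iodobut-2-en-1-yl acetate
Conditions: HF·pyridine, pyridine, THF, 0 °C
Reagents that add atoms: none
Why: Fluoride-driven cleavage of the primary silyl ether in a buffered, non-basic medium avoids acetate migration, Payne rearrangement and opening of the oxirane.

Step 10
Reactants: 16 (2Z)-4-hydroxy-4-[(2S,3R)-3-(hydroxymethyl)-2-farnesyloxiran-2-yl]-2-iodobut-2-en-1-yl acetate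
Product: 17 (2Z)-4-[(2R,3S)-3-formyl-2-farnesyloxiran-2-yl]-2-iodo-4-oxobut-2-en-1-yl acetate
Conditions: (COCl)2, DMSO, CH2Cl2, −78 °C; then iPr2NEt, −78 to −20 °C; used crude
Reagents that add atoms: none
Why: In the Swern oxidation both hydroxyls are converted to alkoxysulfonium ions before base is added, so no hydroxy aldehyde is present to close to a lactol or lactone, and the hindered amine limits addition to the β-iodoenone.

Step 11
Reactants: 17 (2Z)-4-[(2R,3S)-3-formyl-2-farnesyloxiran-2-yl]-2-iodo-4-oxobut-2-en-1-yl acetate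
Product: 19 [(1R,6R)-1-farnesyl-5-hydroxy-2-oxo-7-oxabicyclo[4.1.0]hept-3-en-4-yl]methyl acetate (both C5 epimers), via alkenylchromium(III) species 18 (not isolated)
Conditions: CrCl2 (excess), NiCl2 (cat.), degassed DMF–THF, high dilution, rt; aqueous work-up
Reagents that add atoms: none
Why: Cr(II) reduces NiCl2 to Ni(0), which inserts into the C4–I bond of the (Z)-β-iodoenone with retention; transmetalation to Cr(III) gives the alkenylchromium species 18, whose C4 adds to the C5 aldehyde to form a chromium alkoxide that is hydrolysed on work-up. This is an intramolecular Nozaki–Hiyama–Kishi reaction, a known way to close cycloalkenols from iodoalkene aldehydes. The single ring formed, the six-membered carbocycle C1–C6, closes in a 6-exo-trig mode (C=O exocyclic to the forming ring) because the cis-oxirane holds C2 and C5 on one face and the Z C3=C4 geometry turns C4 towards C5. The only new stereocentre, the C5 carbinol, needs no control (attack anti to O7 is expected to dominate) since step 12 erases it, while C1 and C6 are not touched and cannot enolise. The step needs chemoselectivity for the aldehyde over the C2 ketone, the acetate, the oxirane and the three trisubstituted alkenes, which the aldehyde-selective, non-basic alkenylchromium(III) provides, and the farnesyl chain lies trans to the C5 arm on the oxirane and cannot reach the reacting centres. The aprotic medium and fast intramolecular capture at high dilution are relied on to outrun Cr(II) reduction of the epoxy ketone, loss of acetate from 18 and dimerisation.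

Step 12
Reactants: 19 [(1R,6R)-1-farnesyl-5-hydroxy-2-oxo-7-oxabicyclo[4.1.0]hept-3-en-4-yl]methyl acetate
Product: 20 [(1R,6S)-1-farnesyl-2,5-dioxo-7-oxabicyclo[4.1.0]hept-3-en-4-yl]methyl acetate (target)
Conditions: Dess–Martin periodinane, CH2Cl2, 0 °C to rt
Reagents that add atoms: none
Why: Dess–Martin oxidation of the allylic C5 carbinol gives the ene-dione under non-basic conditions and removes the uncontrolled centre, while C1 and C6 keep their geometry (the C6 descriptor changes only by CIP priority).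

Compound list
1 | methyl 2-[bis(2,2,2-trifluoroethoxy)phosphoryl]acetate | COC(=O)CP(=O)(OCC(F)(F)F)OCC(F)(F)F | starting material
2 | (2E,6E)-farnesyl bromide | BrC/C=C(\C)CC/C=C(\C)CCC=C(C)C | starting material
3 | methyl 2-[bis(2,2,2-trifluoroethoxy)phosphoryl]-2-farnesylacetate (racemic) | COC(=O)C(C/C=C(\C)CC/C=C(\C)CCC=C(C)C)P(=O)(OCC(F)(F)F)OCC(F)(F)F | intermediate
4 | (tert-butyldimethylsilyloxy)acetaldehyde | O=CCO[Si](C)(C)C(C)(C)C | starting material
5 | methyl (2Z)-4-(TBS-oxy)-2-farnesylbut-2-enoate | COC(=O)/C(C/C=C(\C)CC/C=C(\C)CCC=C(C)C)=C\CO[Si](C)(C)C(C)(C)C | intermediate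
6 | (2Z)-4-(TBS-oxy)-2-farnesylbut-2-en-1-ol | OC/C(C/C=C(\C)CC/C=C(\C)CCC=C(C)C)=C\CO[Si](C)(C)C(C)(C)C | intermediate
7 | [(2S,3R)-3-(TBS-oxymethyl)-2-farnesyloxiran-2-yl]methanol | OC[C@]1(C/C=C(\C)CC/C=C(\C)CCC=C(C)C)O[C@@H]1CO[Si](C)(C)C(C)(C)C | intermediate
8 | (2R,3R)-3-(TBS-oxymethyl)-2-farnesyloxirane-2-carbaldehyde | O=C[C@]1(C/C=C(\C)CC/C=C(\C)CCC=C(C)C)O[C@@H]1CO[Si](C)(C)C(C)(C)C | intermediate
9 | trimethyl(prop-2-yn-1-yloxy)silane | C#CCO[Si](C)(C)C | starting material
10 | (Z)-trimethyl{[2,3-bis(trimethylstannyl)prop-2-en-1-yl]oxy}silane | C[Si](C)(C)OC/C([Sn](C)(C)C)=C/[Sn](C)(C)C | intermediate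
11 | (Z)-[3-(trimethylsilyloxy)-2-(trimethylstannyl)prop-1-en-1-yl]lithium (not isolated) | C[Si](C)(C)OC/C([Sn](C)(C)C)=C/[Li] | intermediate
12 | TMS ether of 13 at the primary oxygen (not isolated; both C2 epimers) | C[Si](C)(C)OC/C([Sn](C)(C)C)=C/C(O)[C@]1(C/C=C(\C)CC/C=C(\C)CCC=C(C)C)O[C@@H]1CO[Si](C)(C)C(C)(C)C | intermediate
13 | (2Z)-4-[(2S,3R)-3-(TBS-oxymethyl)-2-farnesyloxiran-2-yl]-2-(trimethylstannyl)but-2-ene-1,4-diol (both C2 epimers) | OC/C([Sn](C)(C)C)=C/C(O)[C@]1(C/C=C(\C)CC/C=C(\C)CCC=C(C)C)O[C@@H]1CO[Si](C)(C)C(C)(C)C | intermediate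
14 | primary acetate of 13 (not isolated) | CC(=O)OC/C([Sn](C)(C)C)=C/C(O)[C@]1(C/C=C(\C)CC/C=C(\C)CCC=C(C)C)O[C@@H]1CO[Si](C)(C)C(C)(C)C | intermediate
15 | (2Z)-4-hydroxy-2-iodo-4-[(2S,3R)-3-(TBS-oxymethyl)-2-farnesyloxiran-2-yl]but-2-en-1-yl acetate | CC(=O)OC/C(I)=C/C(O)[C@]1(C/C=C(\C)CC/C=C(\C)CCC=C(C)C)O[C@@H]1CO[Si](C)(C)C(C)(C)C | intermediate
16 | (2Z)-4-hydroxy-4-[(2S,3R)-3-(hydroxymethyl)-2-farnesyloxiran-2-yl]-2-iodobut-2-en-1-yl acetate | CC(=O)OC/C(I)=C/C(O)[C@]1(C/C=C(\C)CC/C=C(\C)CCC=C(C)C)O[C@@H]1CO | intermediate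
17 | (2Z)-4-[(2R,3S)-3-formyl-2-farnesyloxiran-2-yl]-2-iodo-4-oxobut-2-en-1-yl acetate | CC(=O)OC/C(I)=C/C(=O)[C@]1(C/C=C(\C)CC/C=C(\C)CCC=C(C)C)O[C@@H]1C=O | intermediate
18 | alkenylchromium(III) dichloride derived from 17, Cr in place of I (not isolated) | CC(=O)OC/C([Cr](Cl)Cl)=C/C(=O)[C@]1(C/C=C(\C)CC/C=C(\C)CCC=C(C)C)O[C@@H]1C=O | intermediate
19 | [(1R,6R)-1-farnesyl-5-hydroxy-2-oxo-7-oxabicyclo[4.1.0]hept-3-en-4-yl]methyl acetate (both C5 epimers) | CC(=O)OCC1=CC(=O)[C@]2(C/C=C(\C)CC/C=C(\C)CCC=C(C)C)O[C@@H]2C1O | intermediate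
20 | [(1R,6S)-1-farnesyl-2,5-dioxo-7-oxabicyclo[4.1.0]hept-3-en-4-yl]methyl acetate | CC(=O)OCC1=CC(=O)[C@]2(C/C=C(\C)CC/C=C(\C)CCC=C(C)C)O[C@@H]2C1=O | target

Total step count: 12. Longest linear sequence: 11 (steps 1–5 and 7–12); step 6 is a one-step side branch.

Steps most likely to fail

Step 11 (key step). Three processes may defeat it:
- reductive opening of the oxirane next to the C2 ketone by Cr(II),
- loss of acetate from the alkenylchromium species by β-elimination,
- protodemetalation before ring closure.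

The fallback moves the closure to a lower oxidation level at C2, so that neither an enone nor an epoxy ketone meets Cr(II). It sets out from 15. Silylation of the hindered C2 carbinol (TBSOTf, 2,6-lutidine) gives the bis-silyl ether F1. Buffered HF·pyridine removes only the primary silyl group to give the primary alcohol F2, and Dess–Martin oxidation gives the epoxy aldehyde F3. The Ni/Cr closure then gives the silyl-protected cyclohexenol F4, and HF·pyridine frees the cyclohexenediol F5. A double Dess–Martin oxidation brings the route back at 20.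

Step 7. The risks are tin–lithium exchange at the internal tin or at both tins, and attack of MeLi on the TMS ether, either of which scrambles the regiochemistry of the C3–C4 unit. The fallback builds the same iodoalkene from an alkyne without tin. It sets out from 8. Zn(OTf)2/Et3N-mediated addition of commercial propargyl acetate gives the propargylic alcohol F6, and Dess–Martin oxidation gives the ynone F7. Anti hydroiodination (NaI, AcOH) gives the (Z)-β-iodoenone silyl ether F8. HF·pyridine gives the (Z)-β-iodoenone alcohol F9, and Dess–Martin oxidation of the primary alcohol brings the route back at 17.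

Step 4. The risks are poor facial selectivity and slow turnover, because the directing hydroxyl sees a cis-substituted alkene, the least selective substrate class for this epoxidation. The fallback lets the C5 hydroxyl direct instead, which turns the substrate into the well-behaved 3,3-disubstituted class and requires D-(−)-tartrate for the same oxirane. It sets out from 6. Pivaloylation (PivCl, pyridine) gives the pivalate F10, and HF·pyridine gives the C5 allylic alcohol F11. Epoxidation with Ti(OiPr)4, D-(−)-diethyl tartrate and t-BuOOH gives the epoxy alcohol F12, and TBSCl/imidazole gives the silyl ether F13. DIBAL-H cleavage of the pivalate brings the route back at 7.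

Further compounds
F1 | step 11 | (2Z)-2-iodo-4-(TBS-oxy)-4-[3-(TBS-oxymethyl)-2-farnesyloxiran-2-yl]but-2-en-1-yl acetate, oxirane as in 15 | CC(=O)OC/C(I)=C/C(O[Si](C)(C)C(C)(C)C)[C@]1(C/C=C(\C)CC/C=C(\C)CCC=C(C)C)O[C@@H]1CO[Si](C)(C)C(C)(C)C
F2 | step 11 | (2Z)-4-[3-(hydroxymethyl)-2-farnesyloxiran-2-yl]-2-iodo-4-(TBS-oxy)but-2-en-1-yl acetate, oxirane as in 15 | CC(=O)OC/C(I)=C/C(O[Si](C)(C)C(C)(C)C)[C@]1(C/C=C(\C)CC/C=C(\C)CCC=C(C)C)O[C@@H]1CO
F3 | step 11 | (2Z)-4-[3-formyl-2-farnesyloxiran-2-yl]-2-iodo-4-(TBS-oxy)but-2-en-1-yl acetate, oxirane as in 15 | CC(=O)OC/C(I)=C/C(O[Si](C)(C)C(C)(C)C)[C@]1(C/C=C(\C)CC/C=C(\C)CCC=C(C)C)O[C@@H]1C=O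
F4 | step 11 | [1-farnesyl-5-hydroxy-2-(TBS-oxy)-7-oxabicyclo[4.1.0]hept-3-en-4-yl]methyl acetate, C1/C6 as in 19, C2 and C5 epimers | CC(=O)OCC1=CC(O[Si](C)(C)C(C)(C)C)[C@]2(C/C=C(\C)CC/C=C(\C)CCC=C(C)C)O[C@@H]2C1O
F5 | step 11 | [1-farnesyl-2,5-dihydroxy-7-oxabicyclo[4.1.0]hept-3-en-4-yl]methyl acetate, C1/C6 as in 19, C2 and C5 epimers | CC(=O)OCC1=CC(O)[C@]2(C/C=C(\C)CC/C=C(\C)CCC=C(C)C)O[C@@H]2C1O
F6 | step 7 | 4-hydroxy-4-[3-(TBS-oxymethyl)-2-farnesyloxiran-2-yl]but-2-yn-1-yl acetate, oxirane as in 8, C2 epimers | CC(=O)OCC#CC(O)[C@]1(C/C=C(\C)CC/C=C(\C)CCC=C(C)C)O[C@@H]1CO[Si](C)(C)C(C)(C)C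
F7 | step 7 | 4-oxo-4-[3-(TBS-oxymethyl)-2-farnesyloxiran-2-yl]but-2-yn-1-yl acetate, oxirane as in 8 | CC(=O)OCC#CC(=O)[C@]1(C/C=C(\C)CC/C=C(\C)CCC=C(C)C)O[C@@H]1CO[Si](C)(C)C(C)(C)C
F8 | step 7 | (2Z)-2-iodo-4-oxo-4-[3-(TBS-oxymethyl)-2-farnesyloxiran-2-yl]but-2-en-1-yl acetate, oxirane as in 8 | CC(=O)OC/C(I)=C/C(=O)[C@]1(C/C=C(\C)CC/C=C(\C)CCC=C(C)C)O[C@@H]1CO[Si](C)(C)C(C)(C)C
F9 | step 7 | (2Z)-4-[3-(hydroxymethyl)-2-farnesyloxiran-2-yl]-2-iodo-4-oxobut-2-en-1-yl acetate, oxirane as in 8 | CC(=O)OC/C(I)=C/C(=O)[C@]1(C/C=C(\C)CC/C=C(\C)CCC=C(C)C)O[C@@H]1CO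
F10 | step 4 | (2Z)-4-(TBS-oxy)-2-farnesylbut-2-en-1-yl pivalate | CC(C)(C)C(=O)OC/C(C/C=C(\C)CC/C=C(\C)CCC=C(C)C)=C\CO[Si](C)(C)C(C)(C)C
F11 | step 4 | (2Z)-4-hydroxy-2-farnesylbut-2-en-1-yl pivalate | CC(C)(C)C(=O)OC/C(C/C=C(\C)CC/C=C(\C)CCC=C(C)C)=C\CO
F12 | step 4 | [3-(hydroxymethyl)-2-farnesyloxiran-2-yl]methyl pivalate, oxirane geometry as in 7 | CC(C)(C)C(=O)OC[C@]1(C/C=C(\C)CC/C=C(\C)CCC=C(C)C)O[C@@H]1CO
F13 | step 4 | [3-(TBS-oxymethyl)-2-farnesyloxiran-2-yl]methyl pivalate, oxirane geometry as in 7 | CC(C)(C)C(=O)OC[C@]1(C/C=C(\C)CC/C=C(\C)CCC=C(C)C)O[C@@H]1CO[Si](C)(C)C(C)(C)C
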